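A small charge of substrate, 0.020 M, was split among three first-order-looking exits, and I had to say how much of it reached target at each reagent charge.

    substrate + reagent → target (k1 = 0.47 M⁻¹ min⁻¹)
    substrate → intermediate (k2 = 0.010 min⁻¹)
    reagent + intermediate → side product (k3 = 0.35 M⁻¹ min⁻¹)
    substrate ⇌ dormant form (K4 = 9.9, k4 = 0.0044 min⁻¹)

all flasks: substrate 0.020 M; time 80 min

| run | reagent |
|---|---|
| Wednesday's | 0.0100 M |
| Saturday's | 0.0150 M |
| Thursday's | 0.0200 M |
| Friday's | 0.0300 M |

* [target] at the end for Wednesday's, Saturday's, Thursday's, Friday's, in this order
* the shape of the row from first to last (falls, then rises / rises all the way / rises, then falls / hardly changes / falls all the way)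

- "hardly changes" means that all values lie within two and a half points (for a concentration: within two and a half percent of the largest)
- run time (Wednesday's): 80 min

I began with Wednesday's flask and froze reagent at its charge, which made the step to target pseudo-first-order at 0.00470 min⁻¹. The two other exits from substrate ran at 0.010 min⁻¹ to intermediate and 0.0044 min⁻¹ to dormant form. The way back from dormant form, at 4.44 × 10⁻⁴ min⁻¹, is ten times slower than the way in, so I dropped it.

The rule I carried was target's share, the rate of the step to target over the sum of the three exit rates, which with reagent frozen at its charge came to 24.6%. Those rates add up to 0.0191 min⁻¹, so I reckoned that in 80 min a fraction 78.3% of the substrate left. Charge times fraction gone times share gave 0.00385 M.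

The weak link was the frozen reagent, since that figure spends 38.5% of the reagent charge. So I reforged it with reagent midway between the charge and the end of that spending, 0.00807 M. The share became 20.9%, the rate of the step to target at that reagent over the sum of the three exit rates, and my figure for Wednesday's target became 0.00320 M. With the two other exit constants the same in all four flasks, the share climbs with reagent, so I expected the row to rise.

The forecast gave 0.0032 M, 0.0045 M, 0.0057 M and 0.008 M, rises all the way, on the ground that “More reagent speeds the only step that makes target”.

The simulation gave 0.00317 M, 0.00453 M, 0.00576 M and 0.00787 M, rises all the way.

In Wednesday's flask the step to target had 73% of its turnover behind it by 40.0 min, while substrate fell to 48.0% of its charge and reagent to 73.5% of its own. By 80.0 min substrate stood at 24.0%, reagent at 58.9%, and target had gone from 11.5% to 15.8% of the substrate charged. Wednesday's target over substrate gone read 20.8% at the end, beside my 20.9% from the midway reagent. For Friday's flask the same steps gave 0.00888 M frozen, then midway reagent 0.0256 M, share 45.5% and target 0.00800 M, and that flask ended at 0.00787 M.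

Its constants are assumed; the result is computed.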